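**Analysis of the target**

Target 21 is an azaphilone, a 6H-isochromene-6,8(7H)-dione. Ring A (O2, C1, C3, C4, C4a, C8a) is a 4H-pyran-4-ylidene and ring B (C4a, C5, C6, C7, C8, C8a) a cyclohexenedione; they share the cross-conjugated system C1=C8a, C3=C4, C4a=C5 with the C6 and C8 carbonyl groups. C3 carries an (E)-3-oxoprop-1-enyl chain, and C7 carries a methyl group and the ester oxygen of orsellinic acid 1. C7 is the only stereocentre (R); it is quaternary and lies between two ketones, so it has no neighbour to relay from and cannot be corrected by epimerisation. The sensitive sites are the dienal, the two free phenols, the pyran carbon C1 (a vinylogous ester carbon that nitrogen nucleophiles attack with ring opening) and the tertiary α-acyloxy-β-diketone, which nucleophilic base can cleave by retro-Claisen fragmentation. The difficulty is that the two flanks of C7 are almost alike: C6 and C8 are both ketones, C5 and C8a both sp2 carbons, and only the C1 branch on C8a distinguishes them. The route rests on this feature: ring B without C1 is mirror-symmetric through C7 and C4a, so an open-chain precursor with two identical three-carbon arms on C7 (C8–C8a–C1 and C6–C5–C4a) is prochiral, and C7 becomes stereogenic when the bond C4a–C8a joins the α-carbon of one arm to the β-carbon of the other.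

**Retrosynthetic reasoning**

From 21 the C1′=C2′ double bond of the side chain is cut first, giving aldehyde 19 and the two-carbon ylide 20. The enal is the most fragile part of the molecule, so it is made last and under neutral conditions; a stabilised ylide should give the E isomer.

19 is traced back to 18 by functional group interconversion only. The C3 aldehyde is carried as a dimethyl acetal and the phenols as methoxymethyl ethers, and all three fall in one aqueous acid treatment. Keeping the phenols masked up to this point protects them during the preceding oxidation.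

18 is simplified to 17 by adding hydrogen to C4a and C5. The C4a–C4 bond is best made by attack of a nucleophilic carbon on C4a as an enone β-carbon, which leaves C4a sp3. The forward step is a dehydrogenation that can only run across C4a–C5 because C7 has no hydrogen.

In 17 ring A is cut at C4a–C4 and O2–C3, giving the formyl dienone 12 and the enol ether 15. 12 already holds O2 on C1 and offers, in one of its tautomers, the 1-oxadiene O=C1–C8a=C4a; 15 supplies C3, C4 and the masked C3 aldehyde. The forward reaction is an inverse-demand hetero-Diels–Alder reaction followed by loss of the ketal methoxy group. 15 comes from ketal 14 and this from the commercial ketone 13.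

12 is the hydrolysis product of the enaminone 11. The amine is kept on C1 as long as possible because, while it is there, the two C7 epimers are diastereomers and can be separated.

11 is opened at C4a–C8a to the bis-enaminone 10; this is the key disconnection. It removes ring B and the stereocentre together and leaves a precursor with two identical arms, so the whole stereochemical problem becomes the choice between two diastereotopic arms in one ring closure.

10 is taken back to the bis(dimethylamino) compound 8 by exchange with the amine 9, and 8 to the diketone 6 and two molecules of 7, which supply C1 and C4a. Cutting both arms at the acetyl methyl groups uses the symmetry fully: both arms are made in one operation.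

6 is cut at C7–CH3 to 5 (enolate C-methylation) and 5 at the C7–O bond to the acid 3 and the chloro diketone 4 (carboxylate displacement). Making the hindered ester as a C–O bond at a secondary, doubly activated carbon, before C7 is quaternary, avoids acylating a tertiary alcohol with a di-ortho-substituted benzoic acid. 3 comes from 1 through 2 by methoxymethylation and ester cleavage.

**Alternatives that were turned down**

Alternative 1: Ring B is cut at C6–C7. A chiral triazolium-derived carbene would turn a C6 aldehyde, held on C5 of a preformed pyran-4-ylidene, into an acyl anion equivalent that adds to the C7 ketone of a neighbouring 1,2-diketone. This closes ring B, sets C7 and gives the tertiary alcohol A1.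
- For: intramolecular aldehyde–ketone benzoin reactions that make six-membered tertiary α-ketols are an established, catalytic, enantioselective reaction class; ring A and the side chain are already present.
- Against: the aldehyde is the end of a push–pull system fed by O2 through both C1=C8a and C3=C4, so it is a poor electrophile for the carbene, and as an enal it can divert to homoenolate reactivity at C4a. The acyl anion must also choose C7 over C8.
- Against: A1 is a free tertiary α-ketol between two carbonyl groups, open to acyloin rearrangement. It must then be esterified with a di-ortho-substituted benzoic acid, a bond far easier to make as in step 3. The side chain still needs deprotection and oxidation.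
- Comparison: this alternative is stronger on catalytic use of chirality and on precedent. The chosen route offers instead a recoverable stoichiometric amine, an ester in place from the start, and purification of diastereomers because the amine stays in 11.

Alternative 2: The C7–C8 bond is cut, so ring B becomes an enol lactone with C8 as acyl carbon and C7 as enol carbon. A chiral nucleophilic acyl-transfer catalyst (isothiourea or 4-aminopyridine type) would open the lactone to an acylammonium–enolate ion pair that recombines at carbon, contracting the lactone to the carbocycle and creating the quaternary centre in A2.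
- For: A2 holds the complete skeleton, the ester and the masked enal, so a single acidic deprotection would finish the synthesis. This is clearly better step economy after the key step than here. Enantioselective O-to-C acyl shifts that make quaternary centres are well known.
- Against: those shifts work on enolates that are part of an aromatic heterocycle and transfer an exocyclic acyl group. Here acyl carbon and enolate are tethered through the pyranylidene, the extended α-acyloxylated enolate can be acylated at oxygen or at C5, and the orsellinate on C7 can itself migrate.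
- Against: the N-nucleophilic catalyst also meets C1 of the pyran, where such ring systems are opened by nitrogen nucleophiles. The substrate, a fused enol lactone with a tetrasubstituted exocyclic enol ester of defined geometry and the full side chain, is itself a long synthesis, so the risk is not confined to one step.
- Comparison: the chosen route trades the short endgame for a key-step precursor reached in six simple steps from symmetric, achiral material.

Alternative 3: Both rings are cut at once at C4a–C8a, C3–C4 and O2–C1. Cp*RuCl(cod), a divalent ruthenium complex, would couple the two alkynes of a 1,7-diyne (an ynone arm and a propargyl ketone arm on C7) with the aldehyde C=O of a protected side-chain enal in a [2+2+2] cycloaddition, giving the 3H-isochromene A3.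
- For: it is the most convergent plan, forming three bonds and two rings in one step and bringing in the side chain.
- Against: the step does not create C7. The diyne must already contain the quaternary stereocentre with two different acyl arms, so the problem is only moved to an acyclic compound where the arms are harder to tell apart.
- Against: A3 forms as C3 epimers at the wrong oxidation level (C5H2, C4=C4a) and needs a double-bond shift and dehydrogenation; as a 2H-pyran it can open electrocyclically to a dienone. The aldehyde can insert in two orientations into the unsymmetrical ruthenacycle, and the terminal ynone and enolisable propargyl ketone are sensitive partners.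
- Comparison: this alternative is stronger on bonds formed per step. The chosen route instead solves the stereochemical problem in the ring-forming step itself.

Key step: step 7

Amine 9: the enantiomer that favours the arm leading to (7R) is chosen by trial.
Remark: 12 is a vinylogous acid with several tautomers; it is drawn and named as the hydroxymethylidene form, in which the C7 descriptor stays R.

**Route**

Step 1
Reactants: 1 orsellinic acid
Product: 2 methoxymethyl 2,4-bis(methoxymethoxy)-6-methylbenzoate
Conditions: MOMCl (4 equiv), iPr2NEt (5 equiv), DMF, 0 °C → rt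
Reagents that add atoms: chloromethyl methyl ether, COCCl
Why: O-alkylation of both phenols and the carboxylic acid with a reactive α-chloro ether; the mild temperature avoids decarboxylation of the β-resorcylic acid.

Step 2
Reactants: 2 methoxymethyl 2,4-bis(methoxymethoxy)-6-methylbenzoate
Product: 3 2,4-bis(methoxymethoxy)-6-methylbenzoic acid
Conditions: LiOH·H2O, THF/MeOH/H2O, rt; then 1 M HCl to pH 4, 0 °C
Reagents that add atoms: lithium hydroxide, [Li+].[OH-]
Why: Saponification of the acyl acetal ester, which is far more labile than the aryl MOM ethers; these are stable to base and to a brief cold acidification.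

Step 3
Reactants: 3 2,4-bis(methoxymethoxy)-6-methylbenzoic acid; 4 3-chloropentane-2,4-dione
Product: 5 2,4-dioxopentan-3-yl 2,4-bis(methoxymethoxy)-6-methylbenzoate
Conditions: 3, KHCO3 (1.0 equiv), DMF, rt; then 4 (1.1 equiv), rt
Reagents that add atoms: none
Why: SN2 displacement of a secondary chloride activated by two carbonyl groups by the preformed potassium carboxylate; the hindered acid reacts through its unhindered carboxylate oxygen, and no excess base is present to enolise 4.

Step 4
Reactants: 5 2,4-dioxopentan-3-yl 2,4-bis(methoxymethoxy)-6-methylbenzoate
Product: 6 3-methyl-2,4-dioxopentan-3-yl 2,4-bis(methoxymethoxy)-6-methylbenzoate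
Conditions: MeI (3 equiv), K2CO3 (1.5 equiv), acetone, rt → 40 °C
Reagents that add atoms: iodomethane, CI
Why: C-alkylation of a stabilised β-diketone enolate with a soft electrophile, which makes the prochiral quaternary carbon (future C7); O-methylation is the minor pathway under these conditions.

Step 5
Reactants: 6 3-methyl-2,4-dioxopentan-3-yl 2,4-bis(methoxymethoxy)-6-methylbenzoate; 7 N,N-dimethylformamide dimethyl acetal
Product: 8 (1E,6E)-1,7-bis(dimethylamino)-4-methyl-3,5-dioxohepta-1,6-dien-4-yl 2,4-bis(methoxymethoxy)-6-methylbenzoate
Conditions: 7 (6 equiv), PhMe, 90 °C, N2 sweep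
Reagents that add atoms: none
Why: Condensation of both methyl ketones with the amide acetal to E-enaminones; the quaternary carbon leaves the acetyl methyl groups as the only enolisable positions, so both arms form in one operation.

Step 6
Reactants: 8 (1E,6E)-1,7-bis(dimethylamino)-4-methyl-3,5-dioxohepta-1,6-dien-4-yl 2,4-bis(methoxymethoxy)-6-methylbenzoate; 9 trans-2,5-dimethylpyrrolidine
Product: 10 (1E,6E)-1,7-bis(trans-2,5-dimethylpyrrolidin-1-yl)-4-methyl-3,5-dioxohepta-1,6-dien-4-yl 2,4-bis(methoxymethoxy)-6-methylbenzoate
Conditions: 9 (4 equiv; the antipode that gives the drawn C7 configuration in step 7), PhMe, 100 °C, slow N2 stream; excess 9 recovered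
Reagents that add atoms: none
Why: Amine exchange on a vinylogous amide by addition–elimination, driven by loss of volatile dimethylamine; it is run without acid so that the achiral enaminone does not cyclise early.

Step 7
Reactants: 10 (1E,6E)-1,7-bis(trans-2,5-dimethylpyrrolidin-1-yl)-4-methyl-3,5-dioxohepta-1,6-dien-4-yl 2,4-bis(methoxymethoxy)-6-methylbenzoate
Product: 11 (1R,3E)-3-[(trans-2,5-dimethylpyrrolidin-1-yl)methylidene]-1-methyl-2,6-dioxocyclohex-4-en-1-yl 2,4-bis(methoxymethoxy)-6-methylbenzoate
Conditions: AcOH/CH2Cl2 (1:4), 0.01 M, 0 °C → rt; aq NaHCO3; chromatography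
Reagents that add atoms: none
Why: Proposed new method: in acetic acid one enaminone arm is protonated on oxygen to a vinylogous iminium ion and the α-carbon of the other, still neutral arm (future C8a) adds to its β-carbon (future C4a); the β-amino ketone so formed expels the amine by E1cB and loss of the C8a proton restores the push–pull enaminone. The closest known reaction type is the acid-promoted self-condensation of enaminones, whose first C–C bond forms in this way on the path to 1,3,5-triacylbenzenes, here made intramolecular and, in its logic of group selection, akin to the Hajos–Parrish desymmetrisation of prochiral 1,3-diketones. Ring B closes in a 6-(enolexo)-exo-trig mode: the enamine double bond C1=C8a is exocyclic to the new ring and the attacked C4a=N+ bond is exo as well. C7 is the only new stereocentre that survives, and its configuration is fixed by which diastereotopic arm acts as nucleophile; the C2-symmetric pyrrolidine on both arms makes the two closures diastereomeric, because the tether forces attack on one face of the iminium carbon and that face is matched or mismatched with the flanking methyl groups. The step needs group selectivity between the arms, C- over O-attack and intra- over intermolecular condensation: the first rests on the amine, the second on the reversibility of O-attack (only C-attack can lose amine to a neutral product), the third on dilution. It stops after one event because C7 is quaternary, so ring B cannot aromatise, and the C5=C4a–C8a=C1 diene of 11 is locked s-trans and cannot annulate a third unit. Since the amine stays on C1, the (7R) and (7S) products are diastereomers and the minor one can be removed by chromatography or crystallisation.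

Step 8
Reactants: 11 (1R,3E)-3-[(trans-2,5-dimethylpyrrolidin-1-yl)methylidene]-1-methyl-2,6-dioxocyclohex-4-en-1-yl 2,4-bis(methoxymethoxy)-6-methylbenzoate
Product: 12 (1R,3Z)-3-(hydroxymethylidene)-1-methyl-2,6-dioxocyclohex-4-en-1-yl 2,4-bis(methoxymethoxy)-6-methylbenzoate
Conditions: 1 M aq HCl/THF (1:2), 0 °C, short contact; amine recovered from the aqueous phase
Reagents that add atoms: water, O
Why: Hydrolysis of a vinylogous amide, driven by formation of the strongly acidic 2-formyl-1,3-dione and removal of the amine as its ammonium salt; aryl MOM ethers should survive cold dilute acid for this time, and C7 has no pathway for epimerisation because C1 marks the C8 flank.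

Step 9
Reactants: 13 1,1-dimethoxypropan-2-one
Product: 14 1,1,2,2-tetramethoxypropane
Conditions: HC(OMe)3, MeOH, TsOH·H2O (cat.), rt; NaOMe quench; distillation
Reagents that add atoms: trimethyl orthoformate, COC(OC)OC; methanol, CO
Why: Acid-catalysed ketalisation of a methyl ketone with an orthoester as dehydrating agent.

Step 10
Reactants: 14 1,1,2,2-tetramethoxypropane
Product: 15 2,3,3-trimethoxyprop-1-ene
Conditions: TMSOTf (1.1 equiv), iPr2NEt (1.2 equiv), CH2Cl2, −20 °C → rt; distillation
Reagents that add atoms: none
Why: Silyl triflate-mediated elimination of methanol from a ketal through the oxocarbenium ion; only the ketal carbon can ionise productively, and the hindered base removes a methyl proton to give the terminal enol ether.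

Step 11
Reactants: 12 (1R,3Z)-3-(hydroxymethylidene)-1-methyl-2,6-dioxocyclohex-4-en-1-yl 2,4-bis(methoxymethoxy)-6-methylbenzoate; 15 2,3,3-trimethoxyprop-1-ene
Product: 17 (7R)-3-(dimethoxymethyl)-7-methyl-6,8-dioxo-5,6,7,8-tetrahydro-4aH-isochromen-7-yl 2,4-bis(methoxymethoxy)-6-methylbenzoate (C4a epimers), via the 3-methoxy cycloadduct 16 (not isolated)
Conditions: 15 (4 equiv), PhMe, 60 °C; evaporate; PPTS (0.2 equiv), PhMe, 80 °C
Reagents that add atoms: none
Why: Inverse-electron-demand hetero-Diels–Alder reaction of an α-formyl enone with a 2-alkoxy alkene, as known for 3-formylchromones: the tautomer of 12 with the proton on the C6 oxygen has the 1-oxadiene O=C1–C8a=C4a, the nucleophilic CH2 of 15 bonds to C4a and the formyl oxygen to the ketal carbon. The cyclic mixed ketal 16 then loses methanol under mild acid to the 4H-pyran; the C3 and C4a configurations do not matter because both centres end sp2.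

Step 12
Reactants: 17 (7R)-3-(dimethoxymethyl)-7-methyl-6,8-dioxo-5,6,7,8-tetrahydro-4aH-isochromen-7-yl 2,4-bis(methoxymethoxy)-6-methylbenzoate
Product: 18 (7R)-3-(dimethoxymethyl)-7-methyl-6,8-dioxo-7,8-dihydro-6H-isochromen-7-yl 2,4-bis(methoxymethoxy)-6-methylbenzoate
Conditions: DDQ (1.2 equiv), PhH, rt
Reagents that add atoms: none
Why: Quinone dehydrogenation of a 4H-pyran: hydride abstraction from the doubly allylic C4a–H gives a pyrylium ion, which loses the acidic C5 proton (α to the C6 ketone) to the pyranoquinone methide. Only C4a–H/C5–H can be removed because C7 is quaternary.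

Step 13
Reactants: 18 (7R)-3-(dimethoxymethyl)-7-methyl-6,8-dioxo-7,8-dihydro-6H-isochromen-7-yl 2,4-bis(methoxymethoxy)-6-methylbenzoate
Product: 19 (7R)-3-formyl-7-methyl-6,8-dioxo-7,8-dihydro-6H-isochromen-7-yl 2,4-dihydroxy-6-methylbenzoate
Conditions: 3 M aq HCl/THF (1:3), rt
Reagents that add atoms: water, O
Why: Acid hydrolysis of the dimethyl acetal and of both aryl MOM ethers in one operation; the azaphilone core is formed and handled under acid, and the tertiary ester cannot ionise next to two carbonyl groups.

Step 14
Reactants: 19 (7R)-3-formyl-7-methyl-6,8-dioxo-7,8-dihydro-6H-isochromen-7-yl 2,4-dihydroxy-6-methylbenzoate; 20 (triphenylphosphoranylidene)acetaldehyde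
Product: 21 (7R)-7-methyl-6,8-dioxo-3-[(1E)-3-oxoprop-1-en-1-yl]-7,8-dihydro-6H-isochromen-7-yl 2,4-dihydroxy-6-methylbenzoate
Conditions: 20 (1.1 equiv), CH2Cl2, rt
Reagents that add atoms: none
Why: Wittig olefination with a stabilised formyl ylide, which should give the E-enal under neutral conditions; the ylide is too weakly basic to be quenched by the phenols, and the product enal is less electrophilic than the C3 aldehyde.

**Compound list**

1 | orsellinic acid (2,4-dihydroxy-6-methylbenzoic acid) | Cc1cc(O)cc(O)c1C(=O)O | starting material
2 | methoxymethyl 2,4-bis(methoxymethoxy)-6-methylbenzoate | Cc1cc(OCOC)cc(OCOC)c1C(=O)OCOC | intermediate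
3 | 2,4-bis(methoxymethoxy)-6-methylbenzoic acid | Cc1cc(OCOC)cc(OCOC)c1C(=O)O | intermediate
4 | 3-chloropentane-2,4-dione | CC(=O)C(Cl)C(C)=O | starting material
5 | 2,4-dioxopentan-3-yl 2,4-bis(methoxymethoxy)-6-methylbenzoate | CC(=O)C(OC(=O)c1c(C)cc(OCOC)cc1OCOC)C(C)=O | intermediate
6 | 3-methyl-2,4-dioxopentan-3-yl 2,4-bis(methoxymethoxy)-6-methylbenzoate | CC(=O)C(C)(OC(=O)c1c(C)cc(OCOC)cc1OCOC)C(C)=O | intermediate
7 | N,N-dimethylformamide dimethyl acetal | COC(OC)N(C)C | starting material
8 | (1E,6E)-1,7-bis(dimethylamino)-4-methyl-3,5-dioxohepta-1,6-dien-4-yl 2,4-bis(methoxymethoxy)-6-methylbenzoate | CN(C)/C=C/C(=O)C(C)(OC(=O)c1c(C)cc(OCOC)cc1OCOC)C(=O)/C=C/N(C)C | intermediate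
9 | trans-2,5-dimethylpyrrolidine (one enantiomer; drawn without its stereodescriptors here and in 10, 11 and F6) | CC1CCC(C)N1 | starting material
10 | (1E,6E)-1,7-bis(trans-2,5-dimethylpyrrolidin-1-yl)-4-methyl-3,5-dioxohepta-1,6-dien-4-yl 2,4-bis(methoxymethoxy)-6-methylbenzoate | CC1CCC(C)N1/C=C/C(=O)C(C)(OC(=O)c1c(C)cc(OCOC)cc1OCOC)C(=O)/C=C/N1C(C)CCC1C | intermediate
11 | (1R,3E)-3-[(trans-2,5-dimethylpyrrolidin-1-yl)methylidene]-1-methyl-2,6-dioxocyclohex-4-en-1-yl 2,4-bis(methoxymethoxy)-6-methylbenzoate | Cc1cc(OCOC)cc(OCOC)c1C(=O)O[C@]1(C)C(=O)C=C/C(=C\N2C(C)CCC2C)C1=O | intermediate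
12 | (1R,3Z)-3-(hydroxymethylidene)-1-methyl-2,6-dioxocyclohex-4-en-1-yl 2,4-bis(methoxymethoxy)-6-methylbenzoate (one tautomer of the formyl dienone) | Cc1cc(OCOC)cc(OCOC)c1C(=O)O[C@]1(C)C(=O)C=C/C(=C/O)C1=O | intermediate
13 | 1,1-dimethoxypropan-2-one | CC(=O)C(OC)OC | starting material
14 | 1,1,2,2-tetramethoxypropane | CC(OC)(OC)C(OC)OC | intermediate
15 | 2,3,3-trimethoxyprop-1-ene | C=C(OC)C(OC)OC | intermediate
16 | (7R)-3-(dimethoxymethyl)-3-methoxy-7-methyl-6,8-dioxo-4,4a,5,6,7,8-hexahydro-3H-isochromen-7-yl 2,4-bis(methoxymethoxy)-6-methylbenzoate (C3/C4a diastereomers) | Cc1cc(OCOC)cc(OCOC)c1C(=O)O[C@]1(C)C(=O)CC2CC(OC)(C(OC)OC)OC=C2C1=O | intermediate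
17 | (7R)-3-(dimethoxymethyl)-7-methyl-6,8-dioxo-5,6,7,8-tetrahydro-4aH-isochromen-7-yl 2,4-bis(methoxymethoxy)-6-methylbenzoate (C4a epimers) | Cc1cc(OCOC)cc(OCOC)c1C(=O)O[C@]1(C)C(=O)CC2C=C(C(OC)OC)OC=C2C1=O | intermediate
18 | (7R)-3-(dimethoxymethyl)-7-methyl-6,8-dioxo-7,8-dihydro-6H-isochromen-7-yl 2,4-bis(methoxymethoxy)-6-methylbenzoate | Cc1cc(OCOC)cc(OCOC)c1C(=O)O[C@]1(C)C(=O)C=C2C=C(C(OC)OC)OC=C2C1=O | intermediate
19 | (7R)-3-formyl-7-methyl-6,8-dioxo-7,8-dihydro-6H-isochromen-7-yl 2,4-dihydroxy-6-methylbenzoate | Cc1cc(O)cc(O)c1C(=O)O[C@]1(C)C(=O)C=C2C=C(C=O)OC=C2C1=O | intermediate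
20 | (triphenylphosphoranylidene)acetaldehyde | O=CC=P(c1ccccc1)(c1ccccc1)c1ccccc1 | starting material
21 | (7R)-7-methyl-6,8-dioxo-3-[(1E)-3-oxoprop-1-en-1-yl]-7,8-dihydro-6H-isochromen-7-yl 2,4-dihydroxy-6-methylbenzoate | Cc1cc(O)cc(O)c1C(=O)O[C@]1(C)C(=O)C=C2C=C(/C=C/C=O)OC=C2C1=O | target

**Step count and risks**

Total: 14 steps. Longest linear sequence: 12 steps (1–8 and 11–14, from 1); steps 9 and 10 make the dienophile.

Step 7 (proposed new method). What may go wrong: weak discrimination between the two diastereotopic arms, so that both C7 epimers form in similar amounts; intermolecular condensation competing with ring closure; or stalling because the reactive s-trans conformer of the electrophilic arm is disfavoured next to the quaternary carbon. Fallback by known chemistry, setting out from 3 and coming back at step 8: purchased 2,4-dihydroxy-3-methylbenzaldehyde F1 is dearomatised at its methyl-bearing carbon by a Wessely-type acyloxylation with the trivalent-iodine dicarboxylate F2, made from PhI(OAc)2 and two equivalents of 3 by ligand exchange. The carboxylate is delivered to the position that is oxidised in the usual azaphilone dearomatisation, and this gives the racemic formyl dienone F3. Condensation of F3 with (2R,5R)-2,5-dimethylpyrrolidine F11 gives the enaminone F12 and its (7S) diastereomer F4, which are separated by chromatography or crystallisation; F12 then continues with step 8 in place of 11. This replaces the desymmetrisation by a resolution through the same kind of amine.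

Step 11. What may go wrong: bond formation at the wrong atoms. The dienone tautomer of 12 can react as a carbocyclic diene across C8a and C6, the formyl carbon can be attacked instead of C4a, and the acidic enol can consume the enol ether by O-ketalisation. The reactive tautomer is a minor one, so the cycloaddition may also be slow. Fallback, setting out from 11 and coming back at 17: the silyl enol ether F5 (from 13, TMSOTf, Et3N) is added in a Mukaiyama–Michael reaction (TMSOTf, CH2Cl2, −78 °C) to C4a of 11, whose C1 is shielded by the dimethylpyrrolidine. Aqueous work-up gives the keto enaminone F6. Warming F6 in AcOH lets the enol oxygen of the new ketone displace the amine at C1, the ring closure by which chromones and 4-pyranones are made from enaminones; this gives 17 and returns 9. Step 8 is then not needed.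

Step 6. What may go wrong: incomplete exchange because the amine is flanked by two methyl groups, and premature cyclisation of 8 or of a mono-exchanged intermediate on prolonged heating, which would carry racemic material forward. The preceding condensation (step 5) also risks retro-Claisen cleavage of the non-enolisable diketone by liberated methoxide. Fallback, setting out from 6 and coming back at 10, bypassing steps 5 and 6: soft enolisation (TMSOTf, Et3N) gives the bis(silyl enol ether) F7. Mukaiyama-type addition of F7 to trimethyl orthoformate (BF3·OEt2, CH2Cl2, −78 °C) gives the bis(β-keto acetal) F8. Heating F8 with 9 eliminates methanol by way of the β-methoxy enone, a better acceptor for a hindered amine than a vinylogous amide, and gives 10.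

Step 12. What may go wrong: slow hydride abstraction because the pyran is electron-poor, or capture of the pyrylium intermediate by the reduced quinone. Fallback, setting out from 17 and coming back at 18: 17 is converted (TMSOTf, Et3N) into the silyl dienol ether F9, which is oxidised by Pd(OAc)2 (divalent palladium, MeCN, rt) in a Saegusa–Ito dehydrogenation; β-hydride elimination can only take the C4a hydrogen.

Step 14. What may go wrong: a second homologation of the product enal, conjugate addition of the ylide to C1 of the pyran, or low conversion if the aldehyde is largely hydrated. Fallback, setting out from 18 and coming back at 21: a Müller-Cunradi–Pieroh-type chain extension. Ethyl vinyl ether adds to the oxocarbenium ion of the dimethyl acetal (ZnCl2 cat., EtOAc, 0 °C) to give the β-methoxy mixed acetal F10. Aqueous acid (3 M HCl/THF) then hydrolyses the acetal, eliminates methanol to the E-enal and removes both MOM groups in one operation, so steps 13 and 14 are replaced.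

**Further compounds**

F1 | step 7 | 2,4-dihydroxy-3-methylbenzaldehyde (purchased) | Cc1c(O)ccc(C=O)c1O
F2 | step 7 | phenyl-λ3-iodanediyl bis[2,4-bis(methoxymethoxy)-6-methylbenzoate] | Cc1cc(OCOC)cc(OCOC)c1C(=O)OI(OC(=O)c1c(C)cc(OCOC)cc1OCOC)c1ccccc1
F3 | step 7 | racemic (3Z)-3-(hydroxymethylidene)-1-methyl-2,6-dioxocyclohex-4-en-1-yl 2,4-bis(methoxymethoxy)-6-methylbenzoate | Cc1cc(OCOC)cc(OCOC)c1C(=O)OC1(C)C(=O)C=C/C(=C/O)C1=O
F4 | step 7 | (1S,3E)-3-{[(2R,5R)-2,5-dimethylpyrrolidin-1-yl]methylidene}-1-methyl-2,6-dioxocyclohex-4-en-1-yl 2,4-bis(methoxymethoxy)-6-methylbenzoate | Cc1cc(OCOC)cc(OCOC)c1C(=O)O[C@@]1(C)C(=O)C=C/C(=C\N2[C@H](C)CC[C@H]2C)C1=O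
F11 | step 7 | (2R,5R)-2,5-dimethylpyrrolidine (resolving agent, purchased) | C[C@@H]1CC[C@@H](C)N1
F12 | step 7 | (1R,3E)-3-{[(2R,5R)-2,5-dimethylpyrrolidin-1-yl]methylidene}-1-methyl-2,6-dioxocyclohex-4-en-1-yl 2,4-bis(methoxymethoxy)-6-methylbenzoate (from F3 and F11) | Cc1cc(OCOC)cc(OCOC)c1C(=O)O[C@]1(C)C(=O)C=C/C(=C\N2[C@H](C)CC[C@H]2C)C1=O
F5 | step 11 | 3,3-dimethoxy-2-(trimethylsilyloxy)prop-1-ene | C=C(O[Si](C)(C)C)C(OC)OC
F6 | step 11 | (1R,3E)-4-(3,3-dimethoxy-2-oxopropyl)-3-[(trans-2,5-dimethylpyrrolidin-1-yl)methylidene]-1-methyl-2,6-dioxocyclohexyl 2,4-bis(methoxymethoxy)-6-methylbenzoate (C4 epimers) | Cc1cc(OCOC)cc(OCOC)c1C(=O)O[C@]1(C)C(=O)CC(CC(=O)C(OC)OC)/C(=C\N2C(C)CCC2C)C1=O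
F7 | step 6 | 3-methyl-2,4-bis(trimethylsilyloxy)penta-1,4-dien-3-yl 2,4-bis(methoxymethoxy)-6-methylbenzoate | C=C(O[Si](C)(C)C)C(C)(OC(=O)c1c(C)cc(OCOC)cc1OCOC)C(=C)O[Si](C)(C)C
F8 | step 6 | 1,1,7,7-tetramethoxy-4-methyl-3,5-dioxoheptan-4-yl 2,4-bis(methoxymethoxy)-6-methylbenzoate | COC(OC)CC(=O)C(C)(OC(=O)c1c(C)cc(OCOC)cc1OCOC)C(=O)CC(OC)OC
F9 | step 12 | (7R)-3-(dimethoxymethyl)-7-methyl-8-oxo-6-(trimethylsilyloxy)-7,8-dihydro-4aH-isochromen-7-yl 2,4-bis(methoxymethoxy)-6-methylbenzoate (C4a epimers) | Cc1cc(OCOC)cc(OCOC)c1C(=O)O[C@]1(C)C(O[Si](C)(C)C)=CC2C=C(C(OC)OC)OC=C2C1=O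
F10 | step 14 | (7R)-3-(3-ethoxy-1,3-dimethoxypropyl)-7-methyl-6,8-dioxo-7,8-dihydro-6H-isochromen-7-yl 2,4-bis(methoxymethoxy)-6-methylbenzoate (side-chain diastereomers) | Cc1cc(OCOC)cc(OCOC)c1C(=O)O[C@]1(C)C(=O)C=C2C=C(C(OC)CC(OC)OCC)OC=C2C1=O
A1 | alternative 1 | (7R)-3-[(1E)-3-(tert-butyldimethylsilyloxy)prop-1-en-1-yl]-7-hydroxy-7-methyl-6H-isochromene-6,8(7H)-dione | O[C@]1(C)C(=O)C=C2C=C(/C=C/CO[Si](C)(C)C(C)(C)C)OC=C2C1=O
A2 | alternative 2 | (7R)-3-[(1E)-3,3-dimethoxyprop-1-en-1-yl]-7-methyl-6,8-dioxo-7,8-dihydro-6H-isochromen-7-yl 2,4-bis(methoxymethoxy)-6-methylbenzoate | Cc1cc(OCOC)cc(OCOC)c1C(=O)O[C@]1(C)C(=O)C=C2C=C(/C=C/C(OC)OC)OC=C2C1=O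
A3 | alternative 3 | (7R)-3-[(1E)-3,3-dimethoxyprop-1-en-1-yl]-7-methyl-6,8-dioxo-5,6,7,8-tetrahydro-3H-isochromen-7-yl 2,4-bis(methoxymethoxy)-6-methylbenzoate (both C3 epimers, one drawn) | Cc1cc(OCOC)cc(OCOC)c1C(=O)O[C@]1(C)C(=O)CC2=C[C@H](/C=C/C(OC)OC)OC=C2C1=O
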